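## Retrosynthetic overview

1. The target comes from the 2,15‑diacetoxy‑3‑ketone by hydride reduction (C3); the 2‑oxygen comes from enolate hydroxylation of an ent‑labd‑7‑en‑3‑one (C2).
2. The 7‑ene comes from the 8(17)‑ene by isomerisation; the 8(17)‑ene from chemoselective methylenation of a 3,8‑diketone.
3. The diketone comes from a spiro‑oxepane enedione in one dissolving‑metal operation: C9–O unzipping (frees C15‑OH, sets C9) plus reductive methylation (sets C5, completes the gem‑dimethyl).
4. The spiro‑oxepane enedione comes from a one‑carbon ring expansion (semipinacol 1,2‑shift of the quaternary carbon) of a Hajos–Parrish‑type hydrindenedione with a lithiated, lactone‑derived cyclic N,O‑acetal that carries the whole side chain.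
5. Pieces: hydrindenedione from 2‑methylcyclopentane‑1,3‑dione + ethyl vinyl ketone; N,O‑acetal from 4‑methylcyclohexanone by enzymatic Baeyer–Villiger oxidation. Ring order: five‑membered ring (bought), then ring A (annulation), then ring B (ring expansion of the cyclopentanone).

Assumption: labdane numbering is used for the bicyclic compounds (C1–C10 decalin, C11–C16 side chain on C9, C17 on C8, C18/C19 on C4, C20 on C10); all are in the ent series and R/S descriptors are those of the actual molecules.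

## Route

Step 1
Reactants: 1 4‑methylcyclohexanone
Product: 2 (S)‑5‑methyloxepan‑2‑one
Conditions: cyclohexanone monooxygenase (Acinetobacter), NADPH (cat.), D‑glucose, glucose dehydrogenase, air, Tris buffer pH 8, 25 °C
Reagents that add atoms: dioxygen (O=O)
Why: Enzymatic Baeyer–Villiger oxidation desymmetrises the ketone because the enzyme lets only one of the two enantiotopic CH2 groups migrate to oxygen, which sets the methyl‑bearing stereocentre (C13 of the target, S).

Step 2
Reactants: 2 (S)‑5‑methyloxepan‑2‑one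
Product: 4 1‑[(5S)‑5‑methyloxepan‑2‑yl]‑1H‑benzotriazole, via lactol 3 (not isolated)
Conditions: i‑Bu2AlH (1.05 equiv), CH2Cl2, −78 °C; then 1H‑benzotriazole (1.3 equiv), BF3·OEt2 (1.2 equiv), −78 → 0 °C
Reagents that add atoms: 1H‑benzotriazole (c1ccc2[nH]nnc2c1)
Why: Low‑temperature i‑Bu2AlH reduction stops at the tetrahedral aluminium hemiacetal, which BF3·OEt2 ionises to the seven‑membered oxocarbenium ion that benzotriazole traps (reductive N,O‑acetal formation); C13 is untouched and the new acetal centre is a mixture that is erased later.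

Step 3
Reactants: 5 2‑methylcyclopentane‑1,3‑dione; 6 pent‑1‑en‑3‑one
Product: 8 (R)‑4,7a‑dimethyl‑2,3,7,7a‑tetrahydro‑1H‑indene‑1,5(6H)‑dione, via triketone 7 (not isolated)
Conditions: H2O, 20 °C; then D‑phenylalanine (1.0 equiv), 1 M HClO4 (0.4 equiv), MeCN, 80 °C
Reagents that add atoms: none
Why: Michael addition followed by the amino‑acid‑catalysed Hajos–Parrish–Eder–Sauer–Wiechert aldol condensation builds ring A, and the D‑phenylalanine enamine selects one of the two enantiotopic ring carbonyls, which sets the quaternary centre (C10 of the target) as R in 8.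

Step 4
Reactants: 8 (R)‑4,7a‑dimethyl‑2,3,7,7a‑tetrahydro‑1H‑indene‑1,5(6H)‑dione; 4 1‑[(5S)‑5‑methyloxepan‑2‑yl]‑1H‑benzotriazole
Product: 10 (13S)‑ent‑9,15‑epoxy‑17,19‑dinorlabd‑4‑ene‑3,8‑dione, via carbinol adduct 9 (not isolated)
Conditions: 8, KH (1.05 equiv), THF, 0 → 20 °C; 4, n‑BuLi (1.1 equiv), THF, −78 °C; combine, −78 °C; ZnBr2 (2.5 equiv), −78 → 40 °C; 1 M HCl, 20 °C
Reagents that add atoms: none
Why: Proposed new method: the potassium dienolate of 8 masks the enone while the 2‑lithio‑2‑benzotriazolyl oxepane adds to the cyclopentanone anti to the angular methyl, ZnBr2 then ionises the C–N bond to a cyclic oxocarbenium ion next to the zinc alkoxide, and the allylic quaternary carbon (C10) migrates in a cation‑like semipinacol 1,2‑shift (higher migratory aptitude than the CH2, retention at the migrating centre) to give six‑membered ring B with the C11–C16 chain tied back as a spiro‑oxepane; the closest known reaction type is the Katritzky benzotriazole‑mediated carbon insertion of acyclic Bt–C(Li)(OR)R′ reagents into ketones, not yet shown for a lactone‑derived cyclic N,O‑acetal or for migration of the quaternary centre of a hydrindenone.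

Step 5
Reactants: 10 (13S)‑ent‑9,15‑epoxy‑17,19‑dinorlabd‑4‑ene‑3,8‑dione
Product: 11 (13S)‑ent‑15‑hydroxy‑17‑norlabdane‑3,8‑dione
Conditions: Li (4.2 equiv), NH3(l)/THF, −78 °C; MeI (1.3 equiv), −78 °C; H2O/THF, −78 → 20 °C
Reagents that add atoms: iodomethane (CI)
Why: One dissolving‑metal operation combines Birch‑type reductive methylation of the enone with reductive cleavage of the α‑alkoxy ketone: the C9–O bond is unzipped to the C8 enolate (protecting C8, freeing the C15 alkoxide), axial protonation of the β‑carbanion gives the trans ring fusion at C5, only the C3 enolate is C‑methylated at C4 (the C8 enolate is shielded by quaternary C10), and the cold aqueous quench protonates C9 kinetically anti to the C10 methyl so the side chain ends cis to it.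

Step 6
Reactants: 11 (13S)‑ent‑15‑hydroxy‑17‑norlabdane‑3,8‑dione
Product: 12 (13S)‑ent‑15‑hydroxylabd‑8(17)‑en‑3‑one
Conditions: Ph3PCH3Br (1.6 equiv), KOtBu (1.5 equiv), THF, 0 °C
Reagents that add atoms: methyltriphenylphosphonium bromide (C[P+](c1ccccc1)(c1ccccc1)c1ccccc1.[Br-])
Why: Wittig methylenation is chemoselective for the C8 ketone because the C3 ketone is neopentylic (flanked by the gem‑dimethyl carbon), and it is the standard way 17‑nor‑8‑oxolabdanes are converted to 8(17)‑enes with the C9 configuration kept.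

Step 7
Reactants: 12 (13S)‑ent‑15‑hydroxylabd‑8(17)‑en‑3‑one
Product: 13 (13S)‑ent‑15‑hydroxylabd‑7‑en‑3‑one
Conditions: chloro[N,N′‑bis(3,5‑di‑tert‑butylsalicylidene)‑1,2‑cyclohexanediaminato]cobalt (trivalent cobalt, 2 mol%), PhSiH3 (4 mol%), benzene, 22 °C
Reagents that add atoms: none
Why: Cobalt‑hydride hydrogen‑atom‑transfer isomerisation (Shenvi type): reversible H‑atom addition to the exocyclic CH2 gives the tertiary C8 radical, and the bulky cobalt complex abstracts the unhindered axial H at C7 instead of the tertiary H at C9 beside the quaternary carbon, so the trisubstituted 7‑ene forms under kinetic control without touching any stereocentre.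

Step 8
Reactants: 13 (13S)‑ent‑15‑hydroxylabd‑7‑en‑3‑one
Product: 15 (13S)‑ent‑2α,15‑diacetoxylabd‑7‑en‑3‑one, via hydroxy ketone 14 (not isolated)
Conditions: KN(SiMe3)2 (2.2 equiv), THF, −78 °C; 2‑(phenylsulfonyl)‑3‑phenyloxaziridine (1.3 equiv), −78 °C; Ac2O (4 equiv), DMAP (cat.), −78 → 0 °C
Reagents that add atoms: 2‑(phenylsulfonyl)‑3‑phenyloxaziridine (O=S(=O)(c1ccccc1)N1OC1c1ccccc1); acetic anhydride (CC(=O)OC(C)=O)
Why: Davis α‑hydroxylation of the potassium enolate (only C2 can enolise) followed by in‑flask acetylation of both potassium alkoxides: the oxaziridine approaches C2 anti to the two syn‑axial methyl groups on C10 and C4, which sets the equatorial 2‑oxygen trans to the C10 methyl.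

Step 9
Reactants: 15 (13S)‑ent‑2α,15‑diacetoxylabd‑7‑en‑3‑one
Product: 16 (2S,3S,5S,9R,10S,13S)‑ent‑2α‑acetoxy‑3β‑hydroxylabd‑7‑en‑15‑yl acetate (target)
Conditions: NaBH4 (1.5 equiv), CeCl3·7H2O (1.0 equiv), MeOH/THF, −78 → −40 °C; H2O
Reagents that add atoms: none
Why: Luche‑type borohydride reduction: hydride attacks the 4,4‑dimethyl‑3‑ketone axially from the face opposite the axial C4 and C10 methyl groups, which gives the equatorial 3‑hydroxyl (cis to the C10 methyl, trans to the 2‑acetate), while low temperature and the cerium salt suppress acetyl migration and spare both esters.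

## Compound list

1 | 4‑methylcyclohexanone | CC1CCC(=O)CC1 | starting material
2 | (S)‑5‑methyloxepan‑2‑one | O=C1CC[C@H](C)CCO1 | intermediate
3 | (5S)‑5‑methyloxepan‑2‑ol (lactol, aluminium‑bound, not isolated) | OC1CC[C@H](C)CCO1 | intermediate
4 | 1‑[(5S)‑5‑methyloxepan‑2‑yl]‑1H‑benzotriazole (both epimers at oxepane C2) | C[C@@H]1CCOC(CC1)n2nnc3ccccc23 | intermediate
5 | 2‑methylcyclopentane‑1,3‑dione | CC1C(=O)CCC1=O | starting material
6 | pent‑1‑en‑3‑one (ethyl vinyl ketone) | CCC(=O)C=C | starting material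
7 | 2‑methyl‑2‑(3‑oxopentyl)cyclopentane‑1,3‑dione (not isolated) | CCC(=O)CCC1(C)C(=O)CCC1=O | intermediate
8 | (R)‑4,7a‑dimethyl‑2,3,7,7a‑tetrahydro‑1H‑indene‑1,5(6H)‑dione | O=C1CCC2=C(C)C(=O)CC[C@@]12C | intermediate
9 | (7aR)‑1‑[2‑(1H‑benzotriazol‑1‑yl)‑(5S)‑5‑methyloxepan‑2‑yl]‑1‑hydroxy‑4,7a‑dimethyl‑1,2,3,6,7,7a‑hexahydro‑5H‑inden‑5‑one (hydroxyl cis to the angular methyl; alkoxide/dienolate in the flask, not isolated) | C[C@@H]1CCOC(CC1)(n2nnc3ccccc23)[C@@]4(O)CCC5=C(C)C(=O)CC[C@@]45C | intermediate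
10 | (13S)‑ent‑9,15‑epoxy‑17,19‑dinorlabd‑4‑ene‑3,8‑dione (spiro‑oxepane at C9; C9 configuration uncontrolled and erased in step 5) | O1CC[C@@H](C)CCC12C(=O)CCC3=C(C)C(=O)CC[C@@]23C | intermediate
11 | (13S)‑ent‑15‑hydroxy‑17‑norlabdane‑3,8‑dione (trans ring fusion; C9 side chain cis to the C10 methyl) | OCC[C@@H](C)CC[C@@H]1C(=O)CC[C@@H]2C(C)(C)C(=O)CC[C@@]12C | intermediate
12 | (13S)‑ent‑15‑hydroxylabd‑8(17)‑en‑3‑one | OCC[C@@H](C)CC[C@@H]1C(=C)CC[C@@H]2C(C)(C)C(=O)CC[C@@]12C | intermediate
13 | (13S)‑ent‑15‑hydroxylabd‑7‑en‑3‑one | OCC[C@@H](C)CC[C@@H]1C(C)=CC[C@@H]2C(C)(C)C(=O)CC[C@@]12C | intermediate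
14 | (13S)‑ent‑2α,15‑dihydroxylabd‑7‑en‑3‑one (2‑OH equatorial, trans to the C10 methyl; dipotassium alkoxide in the flask, not isolated) | OCC[C@@H](C)CC[C@@H]1C(C)=CC[C@@H]2C(C)(C)C(=O)[C@@H](O)C[C@@]12C | intermediate
15 | (13S)‑ent‑2α,15‑diacetoxylabd‑7‑en‑3‑one | CC(=O)OCC[C@@H](C)CC[C@@H]1C(C)=CC[C@@H]2C(C)(C)C(=O)[C@@H](OC(C)=O)C[C@@]12C | intermediate
16 | (2S,3S,5S,9R,10S,13S)‑ent‑2α‑acetoxy‑3β‑hydroxylabd‑7‑en‑15‑yl acetate (2‑OAc and 3‑OH both equatorial; 3‑OH cis to the C10 methyl) | CC(=O)OCC[C@@H](C)CC[C@@H]1C(C)=CC[C@@H]2C(C)(C)[C@H](O)[C@@H](OC(C)=O)C[C@@]12C | target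

## Step count and risks

Total steps: 9. Longest linear sequence: 8 (steps 1, 2, 4, 5, 6, 7, 8, 9).

**Step 4 (proposed new ring expansion).** Risks: slow addition of the tertiary benzotriazolyl carbanion to the α‑quaternary ketone, and migration of the ring CH2 instead of the quaternary carbon. Fallback with known chemistry, setting out from 4 and 8 and returning at 10: KOtBu in refluxing THF eliminates benzotriazole from 4 to give the cyclic enol ether (S)‑4‑methyl‑2,3,4,5‑tetrahydrooxepine F1. t‑BuLi (THF, −78 → 0 °C) lithiates it at the oxygen‑bearing vinyl carbon, and this vinyllithium adds to the KH‑derived dienolate of 8 to give the tertiary carbinol (7aR)‑1‑hydroxy‑4,7a‑dimethyl‑1‑[(5S)‑5‑methyl‑4,5,6,7‑tetrahydrooxepin‑2‑yl]‑1,2,3,6,7,7a‑hexahydro‑5H‑inden‑5‑one F2. Camphorsulfonic acid in CH2Cl2 protonates the enol ether and the oxocarbenium ion undergoes the oxonium‑ion‑initiated pinacol ring expansion (Paquette type) to 10.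

**Step 5 (one‑pot unzipping and reductive methylation).** Risks: competing C‑ or O‑methylation of the C8 enolate, over‑methylation at C2, and incomplete C9–O cleavage. Fallback setting out from 10 and returning at 12: SmI2 (divalent samarium, 2.2 equiv, THF/MeOH, −78 °C) cleaves only the α‑alkoxy ketone, and methanol protonates the samarium enolate kinetically to give (13S)‑ent‑15‑hydroxy‑17,19‑dinorlabd‑4‑ene‑3,8‑dione F3. Non‑basic Lombardo methylenation (Zn, CH2Br2, TiCl4) of the saturated ketone gives (13S)‑ent‑15‑hydroxy‑19‑norlabda‑4,8(17)‑dien‑3‑one F4. Ordinary Birch reductive methylation (Li, NH3/THF; MeI) of this dienone then gives 12.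

**Step 7 (alkene isomerisation).** Risks: formation of the tetrasubstituted 8‑ene, or stalling. Fallback setting out from 11 and returning at 13 (steps 6 and 7 are bypassed): KN(SiMe3)2 (2.1 equiv, THF, −78 °C) removes the unhindered axial H at C7, whereas the axial H at C2 of the other ketone is shielded by two syn‑axial methyl groups. N‑(5‑chloro‑2‑pyridyl)bis(trifluoromethanesulfonimide) traps the enolate as (13S)‑ent‑15‑hydroxy‑3‑oxo‑17‑norlabd‑7‑en‑8‑yl trifluoromethanesulfonate F5. Negishi methylation (MeZnCl, Pd(PPh3)4 with zerovalent palladium, THF) then gives 13 with the double bond fixed at C7–C8.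

Further compounds
F1 | step 4 | (S)‑4‑methyl‑2,3,4,5‑tetrahydrooxepine | C[C@@H]1CCOC=CC1
F2 | step 4 | (7aR)‑1‑hydroxy‑4,7a‑dimethyl‑1‑[(5S)‑5‑methyl‑4,5,6,7‑tetrahydrooxepin‑2‑yl]‑1,2,3,6,7,7a‑hexahydro‑5H‑inden‑5‑one | C[C@@H]1CCOC(=CC1)[C@@]2(O)CCC3=C(C)C(=O)CC[C@@]23C
F3 | step 5 | (13S)‑ent‑15‑hydroxy‑17,19‑dinorlabd‑4‑ene‑3,8‑dione | OCC[C@@H](C)CC[C@@H]1C(=O)CCC2=C(C)C(=O)CC[C@@]12C
F4 | step 5 | (13S)‑ent‑15‑hydroxy‑19‑norlabda‑4,8(17)‑dien‑3‑one | OCC[C@@H](C)CC[C@@H]1C(=C)CCC2=C(C)C(=O)CC[C@@]12C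
F5 | step 7 | (13S)‑ent‑15‑hydroxy‑3‑oxo‑17‑norlabd‑7‑en‑8‑yl trifluoromethanesulfonate | OCC[C@@H](C)CC[C@@H]1C(OS(=O)(=O)C(F)(F)F)=CC[C@@H]2C(C)(C)C(=O)CC[C@@]12C
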